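The numbers in the tables were generated by integration for an exercise.

I choose to reckon these flasks by G, not by the pace that X sets.

| flask | Z | G | X | remark | time |
|---|---|---|---|---|---|
| west | 0.010 M | 0.015 M | 10 mM | run made earlier |  |
| south | 0.010 M | 0.015 M | 6.7 mM | run made earlier |  |
| north-east | 0.010 M | 0.015 M | 15 mM | run made earlier |  |
| amber | 0.010 M | 0.0150 M | 10.0 mM | everything together at the start | 20 min |
| teal | 0.010 M (fed, over 15 min) | 0.0150 M | 10.0 mM | all else is in the flask from the start; the feed brings no volume worth counting | 20 min |
| violet | 0.010 M | 0.0150 M | 10.0 mM (fed, over 15 min) | all else is in the flask from the start; the feed brings no volume worth counting | 20 min |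

| run | time / min | Q / % |
|---|---|---|
| west | 2.00 | 13 |
| west | 5.00 | 20 |
| west | 10.0 | 31 |
| west | 15.0 | 34 |
| west | 20.0 | 34 |
| south | 1.33 | 3 |
| south | 2.50 | 16 |
| south | 5.00 | 26 |
| south | 8.00 | 31 |
| south | 15.0 | 34 |
| north-east | 3.00 | 14 |
| north-east | 6.00 | 22 |
| north-east | 10.0 | 28 |
| north-east | 12.0 | 29 |
| north-east | 15.0 | 34 |

(scatter of a reading: 2 percentage points)

- a reading or a percentage of Q counts all its forms, free or not

- the flask that comes out highest in amount of Q, in percent of the Z charged, or "all alike" when all lie within 1.5 percentage points (amber / teal / violet / all alike)
- Q at the end, in percent of the Z charged, amber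
- Q at the end, in percent of the Z charged, teal
- Q at the end, in percent of the Z charged, violet

The readings give me a ladder of times. The first rung is the climb: the west plateau over its first rate gives 5.23 min. The next is the stop: west stands at 34% by 15.0 min, and south and north-east show 34% and 34% at that time, with X from 6.7 mM to 15 mM. So I take X to move the pace and leave the plateau.

The west plateau leaves 66.0% of the Z charged standing, and I read the stop as G's working window closing. The natural logarithm of Z charged over Z left at the west plateau is 0.416, the G dose. Spread evenly over the window, it gives Z a life of 36.1 min, the top rung, longer than the climb and the window. This is a pseudo-first-order reckoning with G's course taken as given, and the even spread is crude, since west has 20% by 5.00 min, more than an even climb to its plateau gives.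

In amber and violet Z stands in the flask from the start, so I give both the dose of west and put them at 34%, and this reckoning does not part them. Teal's Z arrives over 15 min, so I replace its arrival by the mean: it enters halfway through the window and takes half the dose, which gives 18.8%. Averaging over the whole feed gives 18.2%, so the mean errs by 0.60 percentage points.

The forecast names violet highest, with amber 34%, teal 31% and violet 34%, holding that X “does not set the ceiling”.

At 20 min amber gives 37.2%, teal 19.4% and violet 41.4%, so violet is highest.

    Z + G ⇌ Q (K = 61.0 M⁻¹, k = 4.70 M⁻¹ min⁻¹)
    X + G ⇌ J (K = 910 M⁻¹, k = 5.20 M⁻¹ min⁻¹)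
    X + Q ⇌ L, settled at all times (K = 4900 M⁻¹)
    G → E (k = 0.0640 min⁻¹)

Teal's dose at 20 min, 0.215, is half of amber's, the share the mean gave it, while violet lies above my 34%. The neighbour is violet with 0.060 M of G, which is 4.00 times the charge. West's dose multiplied by that ratio gives 81.0%, and at 20 min that flask gives 83.5%, with 16.5% of Z left.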